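Start from a one-step world: substrate goes to target, and the charge gives the yield. This flask has a fork instead.

    substrate → intermediate (k1 = 0.0019 s⁻¹)
    first nucleophile + intermediate → target (k2 = 2.6 M⁻¹ s⁻¹)
    second nucleophile + intermediate → other capture product (k3 = 0.93 M⁻¹ s⁻¹)
    gas ⇌ second nucleophile, rate k4*(csat - [second nucleophile]) (k4 = 0.028 s⁻¹, csat = 22 mM)

| setting | alder | birch | elm | maple | larch |
|---|---|---|---|---|---|
| substrate | 0.082 M | 0.082 M | 0.082 M | 0.082 M | 0.082 M |
| first nucleophile | 0.0300 M | 0.0400 M | 0.0600 M | 0.100 M | 0.150 M |
| gas | 22 mM (held) | 22 mM (held) | 22 mM (held) | 22 mM (held) | 22 mM (held) |
| time | 40 min | 40 min | 40 min | 40 min | 40 min |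

- at the start none of second nucleophile is dissolved
- "hardly changes" means that all values lie within two and a half points (for a concentration: within two and a half percent of the largest)
- run time (alder): 40 min

- share of target in all that became target or other capture product for alder, birch, elm, maple, larch, in this order
- the course of these numbers from the first flask to the last (falls, then rises / falls all the way / hardly changes / rises, then falls / rises all the way)

Divide the rate of step 2 by the rate of step 3. Intermediate cancels, and time goes with it. What remains is the selectivity factor 2.80 times c(first nucleophile) over c(second nucleophile). Gas refills second nucleophile with a half-life of 0.413 min, shorter than the 6.1 min of substrate, so set c(second nucleophile) to csat. Call 7.87 mM the crossover concentration, the c(first nucleophile) at which both captures run equally fast. The share of target in fresh capture is then c(first nucleophile) over c(first nucleophile) plus crossover.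

Take the first extreme: hold c(first nucleophile) at its charge. Alder gives 0.792 and larch 0.950. Real first nucleophile is consumed, so both figures stand too high.

Take the second extreme: let intermediate take first nucleophile until none is left. The alder charge is smaller than the substrate charge, so target stops at 0.366. The larch charge is larger, so put charge minus substrate into the rule from the first moment, which gives 0.896. Crossover is smaller than the alder charge, so expect alder near its lower figure. Expect larch inside its band. Larch's lower figure stands above alder's upper figure by 0.104. With the same substrate and gas, a larger charge holds more first nucleophile at each amount captured, so the fresh share stands higher at each such point. So I expect this course: rises all the way.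

The forecast gave 37 %, 49.2 %, 71 %, 88.3 % and 93.4 %, and said rises all the way. Its ground was that “the low-nucleophile flasks run out of first nucleophile”.

The flask gives 37.0 %, 49.2 %, 70.8 %, 88.3 % and 93.5 %: rises all the way.

Consumption of first nucleophile is the main reason for the low alder share: the alder run without that consumption gives 80.5 % against 37.0 %. After 40.0 min alder holds 0.0274 mM of first nucleophile, far below crossover, so fresh capture there gives target at 0.346 %. Larch holds 74.1 mM, well above crossover, and there the same consumption is just a part of the gap, worth 1.8 percentage points.

The numbers of this flask are those of an exercise.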